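**Retrosynthetic overview**
Ring numbering of the target: C1 (methyl-bearing) = C2, C3 (ring A, the chalcone aryl), C4 (aroyl, ring B), C5 (ring C, 2,4-dihydroxyphenyl), C6 (CH2). The strategy rests on the C4 aroyl C=O lying γ,δ to the C1=C2 alkene while C1 is joined back to C4 through C6–C5. The ketone oxygen can therefore be tied to C1, which makes the target the Claisen product of a (2S,4S)-6-aryl-2-methyl-2-[(E)-styryl]-3,4-dihydro-2H-pyran.
The styryl group comes from Heck arylation of the 2-vinyl dihydropyran with a 3'-iodochalcone; the 6-aryl enol ether comes from Suzuki coupling of a δ-lactone ketene acetal phosphate with the ring B boronic acid.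
The 4-aryl-6-methyl-6-vinyl δ-lactone comes from ozonolytic recasting of a cyclohexenol, made by Wharton transposition of a trans epoxy ketone of an (S)-5-aryl-3-methylcyclohexenone, itself from a desymmetrizing aldol condensation of a 4-arylheptane-2,6-dione.
Ring order: cyclohexenone (aldol), epoxide, cleavage and reclosure as δ-lactone, dihydropyran, then the cyclohexene of the target by the Claisen ring switch; all benzene rings are bought and the six MOM ethers fall last.

Key step: step 24

Assumption: the quinine-derived primary amine in step 6 is taken to give the (S)-enone 8; should it deliver the mirror image, its quinidine-derived pseudoenantiomer is used with no other change.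

**Ring C and the lactone core**

Step 1
Reactants: 1 2,4-dihydroxybenzaldehyde
Product: 2 2,4-bis(methoxymethoxy)benzaldehyde
Conditions: NaH, MOMCl, DMF, 0 °C to rt
Reagents that add atoms: chloromethyl methyl ether, COCCl
Why: Williamson-type O-alkylation of both sodium phenoxides, the hydrogen-bonded 2-OH included, gives the base-stable bis-MOM ether.

Step 2
Reactants: 2 2,4-bis(methoxymethoxy)benzaldehyde
Product: 4 diethyl 2-[2,4-bis(methoxymethoxy)phenyl]-4-hydroxy-4-methyl-6-oxocyclohexane-1,3-dicarboxylate (racemic ketol), via open-chain bis(acetoacetate) adduct 3 (not isolated)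
Conditions: ethyl acetoacetate (2.2 equiv), piperidine (cat.), EtOH, rt
Reagents that add atoms: ethyl acetoacetate, CCOC(=O)CC(C)=O
Why: Knoevenagel condensation, Michael addition of a second acetoacetate and intramolecular aldol closure should give the classical crystalline ketol, whose stereocentres do not matter because all are erased in step 3.

Step 3
Reactants: 4 racemic ketol diester
Product: 5 3-[2,4-bis(methoxymethoxy)phenyl]pentanedioic acid
Conditions: NaOH (50% aq.), EtOH, reflux; then 1 M HCl to pH 4, 0 °C
Reagents that add atoms: sodium hydroxide, [Na+].[OH-]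
Why: Hot alkali reverses the aldol, removes both acetyl groups by retro-Claisen cleavage and saponifies the esters, while the aryl MOM ethers survive base and a brief cold acidification.

Step 4
Reactants: 5 3-arylpentanedioic acid
Product: 6 3-[2,4-bis(methoxymethoxy)phenyl]-N1,N5-dimethoxy-N1,N5-dimethylpentanediamide
Conditions: MeNH(OMe)·HCl, EDC·HCl, HOBt (cat.), N-methylmorpholine, CH2Cl2, 0 °C to rt
Reagents that add atoms: N,O-dimethylhydroxylamine hydrochloride, CNOC.Cl
Why: Carbodiimide amide coupling under near-neutral conditions converts both carboxyl groups into Weinreb amides without touching the acetals.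

Step 5
Reactants: 6 bis-Weinreb amide
Product: 7 4-[2,4-bis(methoxymethoxy)phenyl]heptane-2,6-dione
Conditions: MeMgBr (3 equiv), THF, 0 °C; cold pH 7 buffer quench
Reagents that add atoms: methylmagnesium bromide, C[Mg]Br
Why: Weinreb ketone synthesis: the chelated tetrahedral adducts stop at the ketone stage, and the neutral cold quench avoids a racemic base-mediated aldol closure of the prochiral diketone.

Step 6
Reactants: 7 4-arylheptane-2,6-dione
Product: 8 (S)-5-[2,4-bis(methoxymethoxy)phenyl]-3-methylcyclohex-2-en-1-one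
Conditions: 9-amino-9-deoxy-epi-quinine (20 mol%), AcOH (60 mol%), toluene, −15 °C
Reagents that add atoms: none
Why: Desymmetrizing intramolecular aldol condensation through a chiral primary-amine enamine, in which the catalyst selects one of the two enantiotopic acetyl groups as nucleophile and so sets C5 as S.

Step 7
Reactants: 8 (S)-enone
Product: 9 (2S,3S,5S)-5-[2,4-bis(methoxymethoxy)phenyl]-2,3-epoxy-3-methylcyclohexan-1-one (epoxide oxygen trans to the aryl group)
Conditions: H2O2 (30% aq.), NaOH (aq., cat.), MeOH, 0 °C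
Reagents that add atoms: hydrogen peroxide, OO
Why: Weitz–Scheffer nucleophilic epoxidation, in which hydroperoxide adds axially to C3 anti to the pseudo-equatorial C5 aryl group and the enolate closes on the same face, sets C2 and C3 from C5.

Step 8
Reactants: 9 trans epoxy ketone
Product: 10 (1S,5R)-5-[2,4-bis(methoxymethoxy)phenyl]-1-methylcyclohex-2-en-1-ol (OH trans to the aryl group)
Conditions: N2H4·H2O, AcOH (cat.), MeOH, 0 °C to rt
Reagents that add atoms: none
Why: Wharton transposition: the epoxy hydrazone fragments with loss of dinitrogen to the allylic alcohol, and the tertiary C–O bond is not touched, so its configuration is kept.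

Step 9
Reactants: 10 tertiary allylic alcohol
Product: 12 (2S,4S)-4-[2,4-bis(methoxymethoxy)phenyl]-6-hydroxy-2-methyloxane-2-carbaldehyde (lactol, both anomers), via hydroxy dialdehyde 11 (not isolated)
Conditions: O3, CH2Cl2, NaHCO3, −78 °C (Sudan Red 7B end point); PPh3, −78 °C to rt
Reagents that add atoms: ozone, [O-][O+]=O
Why: Ozonolysis cleaves the only aliphatic alkene faster than the electron-rich arene (dye end point), and the δ-hydroxy aldehyde closes at once to the six-membered lactol through the tertiary oxygen, leaving the aldehyde on the quaternary carbon free.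

Step 10
Reactants: 12 lactol aldehyde
Product: 13 (2S,4S)-4-[2,4-bis(methoxymethoxy)phenyl]-2-methyl-6-oxooxane-2-carbaldehyde
Conditions: Ag2CO3 on Celite, toluene, 80 °C
Reagents that add atoms: none
Why: Fetizon oxidation dehydrogenates lactols far faster than it touches aldehydes, so the lactone forms with the quaternary aldehyde intact.

Step 11
Reactants: 13 lactone aldehyde
Product: 14 (4S,6S)-4-[2,4-bis(methoxymethoxy)phenyl]-6-ethenyl-6-methyloxan-2-one
Conditions: Ph3PCH3Br, KN(SiMe3)2, THF, 0 °C; then 13, −78 to 0 °C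
Reagents that add atoms: methyltriphenylphosphonium bromide, C[P+](c1ccccc1)(c1ccccc1)c1ccccc1.[Br-]
Why: Wittig methylenation with one equivalent of ylide takes the aldehyde well ahead of the lactone, and the quaternary α-carbon cannot epimerize.

**Ring B boronic acid**

Step 12
Reactants: 15 resorcinol
Product: 16 1,3-bis(methoxymethoxy)benzene
Conditions: NaH, MOMCl, DMF, 0 °C to rt
Reagents that add atoms: chloromethyl methyl ether, COCCl
Why: Double O-alkylation of the bis-phenoxide installs the two groups that later direct both lithiations.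

Step 13
Reactants: 16 1,3-bis(methoxymethoxy)benzene
Product: 18 2-iodo-1,3-bis(methoxymethoxy)benzene, via 2-lithio-1,3-bis(methoxymethoxy)benzene 17 (not isolated)
Conditions: n-BuLi, THF, 0 °C; I2, −78 °C to rt
Reagents that add atoms: iodine, II
Why: Directed ortho-metalation removes the C2 proton flanked by both MOM-oxy groups, and iodinolysis of the aryllithium fixes the halogen there.

Step 14
Reactants: 19 3-methylbut-1-yne
Product: 20 (E)-4,4,5,5-tetramethyl-2-(3-methylbut-1-en-1-yl)-1,3,2-dioxaborolane
Conditions: pinacolborane, Cp2Zr(H)Cl (5 mol%), Et3N (10 mol%), neat, sealed tube, 40 °C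
Reagents that add atoms: pinacolborane, CC1(C)OBOC1(C)C
Why: Zirconium-catalysed hydroboration adds H–B syn and anti-Markovnikov across the terminal alkyne, which gives the E alkenylboronate.

Step 15
Reactants: 18 2-iodo-1,3-bis(methoxymethoxy)benzene; 20 (E)-alkenylboronate
Product: 21 1,3-bis(methoxymethoxy)-2-[(E)-3-methylbut-1-enyl]benzene
Conditions: Pd(OAc)2 (3 mol%), SPhos (6 mol%), K3PO4, toluene/H2O, 80 °C
Reagents that add atoms: none
Why: Suzuki–Miyaura coupling with a bulky biarylphosphine copes with the di-ortho-substituted iodide and transfers the alkenyl group with retention of the E geometry.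

Step 16
Reactants: 21 1,3-bis(methoxymethoxy)-2-[(E)-3-methylbut-1-enyl]benzene
Product: 23 {2,4-bis(methoxymethoxy)-3-[(E)-3-methylbut-1-enyl]phenyl}boronic acid, via aryllithium 22 (not isolated)
Conditions: n-BuLi, TMEDA, THF, −20 to 0 °C; B(Oi-Pr)3, −78 °C to rt; then water, 0 °C (pH 6–7)
Reagents that add atoms: triisopropyl borate, CC(C)OB(OC(C)C)OC(C)C; water, O
Why: Directed ortho-metalation can only occur at the two equivalent positions next to a MOM-oxy group, and borate trapping with neutral hydrolysis gives the boronic acid without acid exposure of the acetals.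

**Ring A iodochalcone**

Step 17
Reactants: 24 2,4-dihydroxyacetophenone
Product: 25 1-(2,4-dihydroxy-3-iodophenyl)ethan-1-one
Conditions: I2, HIO3, EtOH/H2O, rt to 40 °C
Reagents that add atoms: iodine, II; iodic acid, O[I](=O)=O
Why: Electrophilic iodination with the iodine/iodic acid couple goes to C3, the position ortho to both hydroxyl groups, and uses every iodine atom.

Step 18
Reactants: 25 3-iodo-2,4-dihydroxyacetophenone
Product: 26 1-[3-iodo-2,4-bis(methoxymethoxy)phenyl]ethan-1-one
Conditions: NaH (2.2 equiv), MOMCl, THF/DMF, 0 °C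
Reagents that add atoms: chloromethyl methyl ether, COCCl
Why: With the base held to two equivalents only the phenoxides form, and O-alkylation protects both, the chelated 2-OH included.

Step 19
Reactants: 27 4-hydroxybenzaldehyde
Product: 28 4-(methoxymethoxy)benzaldehyde
Conditions: NaH, MOMCl, DMF, 0 °C to rt
Reagents that add atoms: chloromethyl methyl ether, COCCl
Why: Simple phenoxide O-alkylation gives the non-enolizable aldol acceptor in protected form.

Step 20
Reactants: 26 iodo acetophenone bis-MOM ether; 28 4-(methoxymethoxy)benzaldehyde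
Product: 29 (E)-1-[3-iodo-2,4-bis(methoxymethoxy)phenyl]-3-[4-(methoxymethoxy)phenyl]prop-2-en-1-one
Conditions: KOH, EtOH/H2O, rt
Reagents that add atoms: none
Why: Claisen–Schmidt condensation of the methyl ketone enolate with the aldehyde and E1cB dehydration gives the E enone, with aryl iodide and acetals inert to base.

**Assembly**

Step 21
Reactants: 14 vinyl lactone
Product: 30 (2S,4S)-4-[2,4-bis(methoxymethoxy)phenyl]-2-ethenyl-2-methyl-3,4-dihydro-2H-pyran-6-yl diphenyl phosphate
Conditions: KN(SiMe3)2 added to 14 and (PhO)2P(O)Cl, HMPA, THF, −78 °C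
Reagents that add atoms: diphenyl chlorophosphate, O=P(Cl)(Oc1ccccc1)Oc1ccccc1
Why: Kinetic enolization of the lactone with in situ O-phosphorylation gives the ketene acetal phosphate before the enolate can rearrange, and neither stereocentre is involved.

Step 22
Reactants: 30 ketene acetal phosphate; 23 ring B boronic acid
Product: 31 (2S,4S)-6-{2,4-bis(methoxymethoxy)-3-[(E)-3-methylbut-1-enyl]phenyl}-4-[2,4-bis(methoxymethoxy)phenyl]-2-ethenyl-2-methyl-3,4-dihydro-2H-pyran
Conditions: Pd(PPh3)4 (5 mol%), 2 M aq. Na2CO3, THF, 45 °C; chromatography on Et3N-treated silica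
Reagents that add atoms: none
Why: Suzuki–Miyaura coupling of a lactone-derived ketene acetal phosphate, in which zerovalent palladium inserts into the C–OP bond, gives the 6-aryl enol ether under basic conditions that this acid-labile group tolerates.

Step 23
Reactants: 31 2-vinyl dihydropyran; 29 iodochalcone
Product: 32 (2S,4S)-2-methyl-2-[(E)-styryl] dihydropyran carrying ring A on the styrene, ring B on C6 and ring C on C4 (the Claisen precursor)
Conditions: Pd2(dba)3 (2.5 mol%), [HP(t-Bu)3]BF4 (10 mol%), Cy2NMe, 1,4-dioxane, 25–40 °C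
Reagents that add atoms: none
Why: Mizoroki–Heck arylation of the only monosubstituted alkene puts the aryl group on the terminal carbon, and since the neighbouring carbon is quaternary the only syn β-hydrogen is the benzylic one, so the E styrene forms, at a temperature below that of the rearrangement.

Step 24
Reactants: 32 2-styryl dihydropyran
Product: 33 hexa-MOM ether of the target, (3S,4R,5S)-cyclohexene
Conditions: o-xylene (degassed), 2,6-di-tert-butyl-4-methylpyridine (5 mol%), silylated glass, sealed tube, 130–140 °C
Reagents that add atoms: none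
Why: On heating, the allyl vinyl ether made of O1, C6(aryl)=C5 of the pyran and C2–CH=CH(ring A) undergoes a concerted [3,3]-sigmatropic Claisen shift in which the O1–C2 bond breaks while pyran C5 bonds to the styryl β-carbon, so that the aryl ketone is released, the alkene moves to C1=C2 of the product and the pyran is traded for the methylcyclohexene. The closest known reactions are the thermal rearrangement of 2-alkenyl-3,4-dihydro-2H-pyrans to 4-acylcyclohexenes and the Ireland–Claisen ring contraction of 6-alkenyl δ-lactones. The carbocycle closes in a six-membered sigmatropic mode through the only transition state that the C3–C4 tether of the pyran allows, a boat of bicyclo[2.2.2]octane shape, and the opening of the pyran is part of the same event. Product C4 is set by suprafacial delivery of the β-carbon to the pyran face that carries the alkenyl group, which is cis to the ring C aryl group and therefore leaves the new aroyl group trans to it, and product C3 is set by the E geometry of the styrene, which in the boat turns ring A to the side of the departing oxygen and hence cis to the aroyl group; C5 is untouched and the old C–O centre is spent. The step needs the concerted [3,3] path to prevail over ionization with scrambling, a [1,3] shift or elimination, and this is secured by the two-carbon tether that keeps bond making intramolecular and on one face, by the aryl donor on the enol ether carbon, the weak tertiary allylic C–O bond and the gain of an aryl ketone, which lower the barrier, and by an acid-free non-polar medium.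

Step 25
Reactants: 33 hexa-MOM ether
Product: 34 CNP0140882.1
Conditions: 3 M aq. HCl, MeOH/THF, 35–40 °C, argon; stopped when the hexaphenol is reached
Reagents that add atoms: none
Why: Acid-catalysed acetal exchange with methanol removes the six aryl MOM ethers, which cleave faster than the skeleton reacts, and the mild temperature should leave the C4 centre, the chalcone and the two alkenes unchanged.

**Compound list**
1 | 2,4-dihydroxybenzaldehyde | O=Cc1ccc(O)cc1O | starting material
2 | 2,4-bis(methoxymethoxy)benzaldehyde | O=Cc1ccc(OCOC)cc1OCOC | intermediate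
3 | diethyl 2,4-diacetyl-3-[2,4-bis(methoxymethoxy)phenyl]pentanedioate (open bis-adduct, stereoisomer mixture) | CCOC(=O)C(C(C)=O)C(c1ccc(OCOC)cc1OCOC)C(C(C)=O)C(=O)OCC | intermediate
4 | diethyl 2-[2,4-bis(methoxymethoxy)phenyl]-4-hydroxy-4-methyl-6-oxocyclohexane-1,3-dicarboxylate (racemic, configuration not defined and erased in step 3) | CCOC(=O)C1C(c2ccc(OCOC)cc2OCOC)C(C(=O)OCC)C(C)(O)CC1=O | intermediate
5 | 3-[2,4-bis(methoxymethoxy)phenyl]pentanedioic acid | OC(=O)CC(CC(=O)O)c1ccc(OCOC)cc1OCOC | intermediate
6 | 3-[2,4-bis(methoxymethoxy)phenyl]-N1,N5-dimethoxy-N1,N5-dimethylpentanediamide | CON(C)C(=O)CC(CC(=O)N(C)OC)c1ccc(OCOC)cc1OCOC | intermediate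
7 | 4-[2,4-bis(methoxymethoxy)phenyl]heptane-2,6-dione | CC(=O)CC(CC(C)=O)c1ccc(OCOC)cc1OCOC | intermediate
8 | (S)-5-[2,4-bis(methoxymethoxy)phenyl]-3-methylcyclohex-2-en-1-one | CC1=CC(=O)C[C@@H](c2ccc(OCOC)cc2OCOC)C1 | intermediate
9 | (2S,3S,5S)-5-[2,4-bis(methoxymethoxy)phenyl]-2,3-epoxy-3-methylcyclohexan-1-one | C[C@@]12O[C@@H]1C(=O)C[C@@H](c3ccc(OCOC)cc3OCOC)C2 | intermediate
10 | (1S,5R)-5-[2,4-bis(methoxymethoxy)phenyl]-1-methylcyclohex-2-en-1-ol | C[C@@]1(O)C=CC[C@@H](c2ccc(OCOC)cc2OCOC)C1 | intermediate
11 | (2S,4S)-4-[2,4-bis(methoxymethoxy)phenyl]-2-hydroxy-2-methylhexanedial | C[C@@](O)(C=O)C[C@H](c1ccc(OCOC)cc1OCOC)CC=O | intermediate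
12 | (2S,4S)-4-[2,4-bis(methoxymethoxy)phenyl]-6-hydroxy-2-methyloxane-2-carbaldehyde (both anomers) | C[C@@]1(C=O)C[C@H](c2ccc(OCOC)cc2OCOC)CC(O)O1 | intermediate
13 | (2S,4S)-4-[2,4-bis(methoxymethoxy)phenyl]-2-methyl-6-oxooxane-2-carbaldehyde | C[C@@]1(C=O)C[C@H](c2ccc(OCOC)cc2OCOC)CC(=O)O1 | intermediate
14 | (4S,6S)-4-[2,4-bis(methoxymethoxy)phenyl]-6-ethenyl-6-methyloxan-2-one | C[C@@]1(C=C)C[C@H](c2ccc(OCOC)cc2OCOC)CC(=O)O1 | intermediate
15 | resorcinol | Oc1cccc(O)c1 | starting material
16 | 1,3-bis(methoxymethoxy)benzene | COCOc1cccc(OCOC)c1 | intermediate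
17 | 2-lithio-1,3-bis(methoxymethoxy)benzene | COCOc1cccc(OCOC)c1[Li] | intermediate
18 | 2-iodo-1,3-bis(methoxymethoxy)benzene | COCOc1cccc(OCOC)c1I | intermediate
19 | 3-methylbut-1-yne | CC(C)C#C | starting material
20 | (E)-4,4,5,5-tetramethyl-2-(3-methylbut-1-en-1-yl)-1,3,2-dioxaborolane | CC(C)/C=C/B1OC(C)(C)C(C)(C)O1 | intermediate
21 | 1,3-bis(methoxymethoxy)-2-[(E)-3-methylbut-1-enyl]benzene | COCOc1cccc(OCOC)c1/C=C/C(C)C | intermediate
22 | {2,4-bis(methoxymethoxy)-3-[(E)-3-methylbut-1-enyl]phenyl}lithium | COCOc1ccc([Li])c(OCOC)c1/C=C/C(C)C | intermediate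
23 | {2,4-bis(methoxymethoxy)-3-[(E)-3-methylbut-1-enyl]phenyl}boronic acid | COCOc1ccc(B(O)O)c(OCOC)c1/C=C/C(C)C | intermediate
24 | 2,4-dihydroxyacetophenone | CC(=O)c1ccc(O)cc1O | starting material
25 | 1-(2,4-dihydroxy-3-iodophenyl)ethan-1-one | CC(=O)c1ccc(O)c(I)c1O | intermediate
26 | 1-[3-iodo-2,4-bis(methoxymethoxy)phenyl]ethan-1-one | CC(=O)c1ccc(OCOC)c(I)c1OCOC | intermediate
27 | 4-hydroxybenzaldehyde | O=Cc1ccc(O)cc1 | starting material
28 | 4-(methoxymethoxy)benzaldehyde | O=Cc1ccc(OCOC)cc1 | intermediate
29 | (E)-1-[3-iodo-2,4-bis(methoxymethoxy)phenyl]-3-[4-(methoxymethoxy)phenyl]prop-2-en-1-one | COCOc1ccc(/C=C/C(=O)c2ccc(OCOC)c(I)c2OCOC)cc1 | intermediate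
30 | (2S,4S)-4-[2,4-bis(methoxymethoxy)phenyl]-2-ethenyl-2-methyl-3,4-dihydro-2H-pyran-6-yl diphenyl phosphate | C[C@@]1(C=C)C[C@H](c2ccc(OCOC)cc2OCOC)C=C(OP(=O)(Oc2ccccc2)Oc2ccccc2)O1 | intermediate
31 | (2S,4S)-6-{2,4-bis(methoxymethoxy)-3-[(E)-3-methylbut-1-enyl]phenyl}-4-[2,4-bis(methoxymethoxy)phenyl]-2-ethenyl-2-methyl-3,4-dihydro-2H-pyran | C[C@@]1(C=C)C[C@H](c2ccc(OCOC)cc2OCOC)C=C(c2ccc(OCOC)c(/C=C/C(C)C)c2OCOC)O1 | intermediate
32 | (2S,4S)-2-methyl-2-[(E)-2-aryl-ethenyl] dihydropyran, aryl = 2,6-bis(methoxymethoxy)-3-{(E)-3-[4-(methoxymethoxy)phenyl]prop-2-enoyl}phenyl; ring B aryl on C6 and ring C aryl on C4, alkenyl cis to the C4 aryl | C[C@@]1(/C=C/c2c(OCOC)ccc(C(=O)/C=C/c3ccc(OCOC)cc3)c2OCOC)C[C@H](c2ccc(OCOC)cc2OCOC)C=C(c2ccc(OCOC)c(/C=C/C(C)C)c2OCOC)O1 | intermediate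
33 | hexa-MOM ether of the target, (3S,4R,5S); C3/C4 cis, C4/C5 trans | CC1=C[C@H](c2c(OCOC)ccc(C(=O)/C=C/c3ccc(OCOC)cc3)c2OCOC)[C@H](C(=O)c2ccc(OCOC)c(/C=C/C(C)C)c2OCOC)[C@@H](c2ccc(OCOC)cc2OCOC)C1 | intermediate
34 | CNP0140882.1, (3S,4R,5S) | CC1=C[C@H](c2c(O)ccc(C(=O)/C=C/c3ccc(O)cc3)c2O)[C@H](C(=O)c2ccc(O)c(/C=C/C(C)C)c2O)[C@@H](c2ccc(O)cc2O)C1 | target

**Step count**
Total step count: 25. Longest linear sequence: 16 steps (steps 1–11 and 21–25).

**Steps most likely to fail**

Step 24 (Claisen ring switch). What may go wrong: heterolysis of the tertiary, styrene-conjugated C2–O bond running ahead of C–C bond formation, followed by a [1,3] shift, loss of alkene geometry or elimination to a triene; or too slow a shift at the crowded C3–C4 bond below the decomposition temperature. Fallback: the same ring switch one oxidation level higher, as the Ireland–Claisen ring contraction of the 6-styryl δ-lactone, where the silyloxy donor lets the concerted boat path run at 60–100 °C. It sets out from lactone aldehyde 13 and comes back at 33. Takai-type boryl olefination of 13 (CrCl2, Cl2CHB(pin), LiI, THF) should give the (E)-alkenylboronate lactone F1, and Suzuki–Miyaura coupling of F1 with iodide 29 (Pd(OAc)2, SPhos, K3PO4, THF/H2O, rt) the 6-styryl lactone F2. LiN(SiMe3)2 added to F2 and Me3SiCl/Et3N in THF at −78 °C gives the trimethylsilyl ketene acetal F3, which on warming in toluene should rearrange through the same boat to the silyl ester F4; aqueous work-up frees the cyclohexenecarboxylic acid F5 with C3, C4 and C5 as in 33. Acylative Suzuki–Miyaura coupling of F5 with boronic acid 23 (pivalic anhydride, Pd(OAc)2, P(4-MeOC6H4)3, THF/H2O, 60 °C) then gives 33.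

Step 23 (Heck arylation). What may go wrong: slow insertion of the di-ortho-substituted arylpalladium species into the neopentyl-type vinyl group, β-alkoxide elimination from the alkylpalladium intermediate or ionization of the tertiary allylic enol ether by zerovalent palladium, each of which opens the pyran; or rearrangement of the product before isolation. Fallback: form the aryl–alkenyl bond by Suzuki–Miyaura coupling before the enol ether exists, so that no alkylpalladium species with a β-oxygen arises. It sets out from lactone aldehyde 13 and comes back at 32. Compound 13 is taken to the alkenylboronate lactone F1 and on to the 6-styryl lactone F2 exactly as written above. KN(SiMe3)2 added to F2 and (PhO)2P(O)Cl at −78 °C (in situ trapping, which also keeps the enolate away from the chalcone) gives the styryl ketene acetal phosphate F6, and coupling of F6 with boronic acid 23 under the conditions of step 22 gives 32.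

Step 25 (removal of six MOM ethers). What may go wrong: under protic acid, cyclization of freed phenols (ketal formation at the C4 ketone with neighbouring ortho-hydroxyl groups, chromane formation with the ring alkene or the methylbutenyl group, flavanone closure of the 2'-hydroxychalcone), epimerization at C4, or incomplete cleavage. Fallback: non-protic acetal exchange in place of acid solvolysis. It sets out from 33 and comes back at 34. Me3SiOTf with 2,2'-bipyridyl in CH2Cl2 at 0 °C should turn each aryl MOM ether into the aryl trimethylsilyl ether, giving the hexakis(trimethylsilyl) ether F7, and neutral methanolysis (MeOH, pH 7 buffer, rt) of F7 gives 34.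

Further compounds
F1 | step 24 | (4S,6S)-4-[2,4-bis(methoxymethoxy)phenyl]-6-methyl-6-[(E)-2-(4,4,5,5-tetramethyl-1,3,2-dioxaborolan-2-yl)ethenyl]oxan-2-one | C[C@@]1(/C=C/B2OC(C)(C)C(C)(C)O2)C[C@H](c2ccc(OCOC)cc2OCOC)CC(=O)O1
F2 | step 24 | (4S,6S)-6-styryl lactone carrying the ring A chalcone aryl on the alkene | C[C@@]1(/C=C/c2c(OCOC)ccc(C(=O)/C=C/c3ccc(OCOC)cc3)c2OCOC)C[C@H](c2ccc(OCOC)cc2OCOC)CC(=O)O1
F3 | step 24 | trimethylsilyl ketene acetal of F2, (2S,4S)-2-methyl-2-styryl-6-(trimethylsilyloxy)-3,4-dihydro-2H-pyran | C[C@@]1(/C=C/c2c(OCOC)ccc(C(=O)/C=C/c3ccc(OCOC)cc3)c2OCOC)C[C@H](c2ccc(OCOC)cc2OCOC)C=C(O[Si](C)(C)C)O1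
F4 | step 24 | trimethylsilyl ester of the cyclohexenecarboxylic acid, configuration as in 33 | CC1=C[C@H](c2c(OCOC)ccc(C(=O)/C=C/c3ccc(OCOC)cc3)c2OCOC)[C@H](C(=O)O[Si](C)(C)C)[C@@H](c2ccc(OCOC)cc2OCOC)C1
F5 | step 24 | cyclohexenecarboxylic acid with CO2H in place of the ring B aroyl group, configuration as in 33 | CC1=C[C@H](c2c(OCOC)ccc(C(=O)/C=C/c3ccc(OCOC)cc3)c2OCOC)[C@H](C(=O)O)[C@@H](c2ccc(OCOC)cc2OCOC)C1
F6 | step 23 | (2S,4S)-2-methyl-2-styryl-3,4-dihydro-2H-pyran-6-yl diphenyl phosphate (ketene acetal phosphate of F2) | C[C@@]1(/C=C/c2c(OCOC)ccc(C(=O)/C=C/c3ccc(OCOC)cc3)c2OCOC)C[C@H](c2ccc(OCOC)cc2OCOC)C=C(OP(=O)(Oc2ccccc2)Oc2ccccc2)O1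
F7 | step 25 | hexakis(trimethylsilyl) ether of 34 | CC1=C[C@H](c2c(O[Si](C)(C)C)ccc(C(=O)/C=C/c3ccc(O[Si](C)(C)C)cc3)c2O[Si](C)(C)C)[C@H](C(=O)c2ccc(O[Si](C)(C)C)c(/C=C/C(C)C)c2O[Si](C)(C)C)[C@@H](c2ccc(O[Si](C)(C)C)cc2O[Si](C)(C)C)C1
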